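**Plan**
- Retrosynthetic cuts, in order: C11=C12 (Wittig), C11′=C12′ (Wittig with the C10 dialdehyde), C8′–C9′ (Sonogashira), C7=C8 (Horner–Wadsworth–Emmons), then C5=C6 and C5′=C6′ of both rings.
- Enabling feature: ring B is a cyclohexene whose tetrasubstituted C5′=C6′ bond is conjugated to C7′ and whose only stereocentre, C3′, lies between two CH2 groups. C5′=C6′ is therefore closed by aldol condensation of acyclic keto aldehyde 10 to enal 12; ring A is the same ring with two more oxygens, so it is also made from 12.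
- Forward order: acyclic chain (steps 1–5), ring closure (step 6), ring B alkyne and the C15 and C25 phosphonium salts (steps 7–14), ring A C15 aldehyde (steps 15–21), union and desilylation (steps 22–23).
- Stereochemistry: C3′ and C3 both come from one Brown methallylboration (step 3); C6 and C5 from Sharpless epoxidation (step 16) and inverting hydrolysis at C5 (step 17); alkene geometry from (E)-iodide 18, all-E dialdehyde 21 and E-selective olefinations.

Key step: step 6

Remark: the SMILES is read as (3S,5S,6S,3′R), that is 3-OH and 5-OH cis and 6-OH trans to both; carotenoid numbering is used for positions, with primes for the ring B half.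

**Route**

Step 1
Reactants: 1 2,2-dimethylpent-4-enal
Product: 2 1-methoxy-3,3-dimethylhexa-1,5-diene (E/Z mixture)
Conditions: MeOCH2PPh3Cl, KOt-Bu, THF, 0 °C → rt
Reagents that add atoms: (methoxymethyl)triphenylphosphonium chloride, COC[P+](c1ccccc1)(c1ccccc1)c1ccccc1.[Cl-]
Why: Wittig reaction of the non-enolisable, α-quaternary aldehyde with methoxymethylidene(triphenyl)phosphorane should give the enol ether of the one-carbon-longer aldehyde and leave the terminal alkene alone.

Step 2
Reactants: 2 1-methoxy-3,3-dimethylhexa-1,5-diene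
Product: 3 3,3-dimethylhex-5-enal
Conditions: 2 M HCl, THF, rt
Reagents that add atoms: water, O
Why: Acid-catalysed enol ether hydrolysis completes the one-carbon aldehyde homologation in dilute aqueous acid, to which the isolated monosubstituted alkene is inert.

Step 3
Reactants: 3 3,3-dimethylhex-5-enal; 4 2-methylallylmagnesium chloride
Product: 7 (R)-2,6,6-trimethylnona-1,8-dien-4-ol, via B-methallyldiisopinocampheylborane 5 (not isolated), via borinate ester 6 (not isolated)
Conditions: (+)-Ipc2BOMe [from (−)-α-pinene], Et2O, −78 °C → rt; then 3, −78 °C; NaOH, H2O2, 0 °C → rt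
Reagents that add atoms: none
Why: Brown asymmetric methallylboration through a chair-like six-membered transition state, in which the isopinocampheyl groups from (−)-α-pinene should direct the methallyl group to the Re face of the aldehyde and so set the future C3′/C3 centre as 4R in 7.

Step 4
Reactants: 7 (R)-2,6,6-trimethylnona-1,8-dien-4-ol
Product: 8 (R)-tert-butyldiphenyl[(2,6,6-trimethylnona-1,8-dien-4-yl)oxy]silane
Conditions: t-BuPh2SiCl, imidazole, DMAP (cat.), DMF, rt
Reagents that add atoms: tert-butyl(chloro)diphenylsilane, CC(C)(C)[Si](Cl)(c1ccccc1)c1ccccc1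
Why: Standard silylation of a secondary alcohol; the tert-butyldiphenylsilyl ether is chosen because it is a poor leaving group in the ring closure and should withstand ozone, PPh3·HBr and aqueous HClO4 later in the route.

Step 5
Reactants: 8 (R)-tert-butyldiphenyl[(2,6,6-trimethylnona-1,8-dien-4-yl)oxy]silane
Product: 10 (S)-5-(tert-butyldiphenylsilyloxy)-3,3-dimethyl-7-oxooctanal, via bis-ozonide 9 (not isolated)
Conditions: O3, CH2Cl2, −78 °C; then PPh3, −78 °C → rt
Reagents that add atoms: ozone, [O-][O+]=O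
Why: Ozonolysis with reductive work-up cleaves both 1-alkenes in one operation, the allyl terminus to the C7′ aldehyde and the methallyl group to the C5′ methyl ketone, without touching the silyl ether or the stereocentre.

Step 6
Reactants: 10 (S)-5-(tert-butyldiphenylsilyloxy)-3,3-dimethyl-7-oxooctanal
Product: 12 (R)-4-(tert-butyldiphenylsilyloxy)-2,6,6-trimethylcyclohex-1-ene-1-carbaldehyde, via cyclic aldol adduct 11 (not isolated)
Conditions: pyrrolidine (20 mol %), AcOH (20 mol %), CH2Cl2, 0 °C → rt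
Reagents that add atoms: none
Why: Pyrrolidine condenses with the unhindered C7′ aldehyde to an enamine whose C6′ carbon adds to the C5′ ketone, and the β-hydroxy iminium ion then loses water by enamine-assisted E1cB elimination and is hydrolysed to the tetrasubstituted enal; this is the classical secondary-amine/carboxylic-acid intramolecular aldol condensation of keto aldehydes to cycloalkene carbaldehydes. Ring B closes in the 6-(enolexo)-exo-trig mode by the C6′–C5′ bond. No stereocentre is formed, and C3′, set in step 3 and flanked by two CH2 groups, cannot epimerise. The step needs the aldehyde enamine to react rather than a ketone enolate or enamine, which would give an acetylcyclohexene or expel the β-silyloxy group; the much faster enamine formation of a primary aldehyde than of a methyl ketone and the absence of strong base should secure this. The product should be safe from dienamine formation and loss of the silyloxy group because its aldehyde, wedged between the gem-dimethyl carbon and the tetrasubstituted alkene, condenses with the amine only slowly and a silanolate is a poor leaving group.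

Step 7
Reactants: 12 (R)-4-(tert-butyldiphenylsilyloxy)-2,6,6-trimethylcyclohex-1-ene-1-carbaldehyde
Product: 13 (R)-tert-butyl{[4-(2,2-dibromoethenyl)-3,5,5-trimethylcyclohex-3-en-1-yl]oxy}diphenylsilane
Conditions: CBr4, PPh3, Zn, CH2Cl2, 0 °C → rt
Reagents that add atoms: carbon tetrabromide, BrC(Br)(Br)Br
Why: First half of the Corey–Fuchs alkyne synthesis, a Wittig-type dibromo-olefination by the small, reactive ylide Ph3P=CBr2, which should also attack hindered cyclocitral-type aldehydes, with Zn keeping the medium free of acidic phosphorus bromides.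

Step 8
Reactants: 13 (R)-tert-butyl{[4-(2,2-dibromoethenyl)-3,5,5-trimethylcyclohex-3-en-1-yl]oxy}diphenylsilane
Product: 15 (R)-tert-butyl[(4-ethynyl-3,5,5-trimethylcyclohex-3-en-1-yl)oxy]diphenylsilane, via lithium acetylide 14 (not isolated)
Conditions: n-BuLi (2.2 equiv), THF, −78 °C → 0 °C; then H2O
Reagents that add atoms: none
Why: Second half of the Corey–Fuchs sequence, in which bromine–lithium exchange, 1,2-shift of the carbenoid (Fritsch–Buttenberg–Wiechell) and deprotonation give the lithium acetylide, which water protonates to the terminal alkyne C7′≡C8′.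

Step 9
Reactants: 16 but-2-yn-1-ol
Product: 18 (E)-3-iodobut-2-en-1-ol, via alkenylzirconium species 17 (not isolated)
Conditions: Cp2Zr(H)Cl (2.5 equiv), THF, rt; then I2, −78 °C → 0 °C
Reagents that add atoms: iodine, II
Why: Hydrozirconation of the 2-alkynol is a syn addition that, with excess Cp2Zr(H)Cl, should equilibrate to the isomer with zirconium on the methyl-bearing carbon, and iodinolysis with retention then gives the (E)-iodoalkene.

Step 10
Reactants: 15 (R)-tert-butyl[(4-ethynyl-3,5,5-trimethylcyclohex-3-en-1-yl)oxy]diphenylsilane; 18 (E)-3-iodobut-2-en-1-ol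
Product: 19 (E)-5-[(R)-4-(tert-butyldiphenylsilyloxy)-2,6,6-trimethylcyclohex-1-en-1-yl]-3-methylpent-2-en-4-yn-1-ol
Conditions: Pd(PPh3)4 (5 mol %), CuI (10 mol %), i-Pr2NH, THF, rt
Reagents that add atoms: none
Why: Sonogashira coupling of the terminal alkyne with the alkenyl iodide forms C8′–C9′ with retention of the E geometry and tolerates the free primary hydroxyl.

Step 11
Reactants: 19 (E)-5-[(R)-4-(tert-butyldiphenylsilyloxy)-2,6,6-trimethylcyclohex-1-en-1-yl]-3-methylpent-2-en-4-yn-1-ol
Product: 20 [(E)-5-{(R)-4-(tert-butyldiphenylsilyloxy)-2,6,6-trimethylcyclohex-1-en-1-yl}-3-methylpent-2-en-4-yn-1-yl]triphenylphosphonium bromide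
Conditions: PPh3·HBr, CH2Cl2/MeOH, rt
Reagents that add atoms: triphenylphosphine hydrobromide, [Br-].c1ccc(cc1)[PH+](c1ccccc1)c1ccccc1
Why: Allylic alcohols are converted by PPh3·HBr into allylic phosphonium bromides through the delocalised cation, which the phosphine captures at the unhindered primary terminus (the standard preparation of polyene Wittig salts), and the tert-butyldiphenylsilyl ether should tolerate this weak acid.

Step 12
Reactants: 20 the C15 phosphonium bromide; 21 (2E,4E,6E)-2,7-dimethylocta-2,4,6-trienedial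
Product: 23 (2E,4E,6E,8E,10E)-13-[(R)-4-(tert-butyldiphenylsilyloxy)-2,6,6-trimethylcyclohex-1-en-1-yl]-2,7,11-trimethyltrideca-2,4,6,8,10-pentaen-12-ynal, via phosphorus ylide 22 (not isolated)
Conditions: 21 (3 equiv), NaOMe, CH2Cl2/MeOH, 0 °C → rt; then 50 °C, dark
Reagents that add atoms: none
Why: Wittig olefination of the semi-stabilised allylic ylide with an excess of the symmetrical dialdehyde should give the mono-adduct with the new C11′=C12′ bond, whose sterically hindered Z isomer is expected to isomerise to E on warming while the all-E triene of 21 is carried over unchanged.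

Step 13
Reactants: 23 the C25 polyenynal
Product: 24 (2E,4E,6E,8E,10E)-13-[(R)-4-(tert-butyldiphenylsilyloxy)-2,6,6-trimethylcyclohex-1-en-1-yl]-2,7,11-trimethyltrideca-2,4,6,8,10-pentaen-12-yn-1-ol
Conditions: NaBH4, MeOH/CH2Cl2, 0 °C
Reagents that add atoms: none
Why: Chemoselective 1,2-reduction of the polyenal by NaBH4 gives the primary allylic alcohol, nothing else in 23 being reducible under these conditions.

Step 14
Reactants: 24 the C25 polyenynol
Product: 25 [(2E,4E,6E,8E,10E)-13-{(R)-4-(tert-butyldiphenylsilyloxy)-2,6,6-trimethylcyclohex-1-en-1-yl}-2,7,11-trimethyltrideca-2,4,6,8,10-pentaen-12-yn-1-yl]triphenylphosphonium bromide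
Conditions: PPh3·HBr, CH2Cl2/MeOH, rt
Reagents that add atoms: triphenylphosphine hydrobromide, [Br-].c1ccc(cc1)[PH+](c1ccccc1)c1ccccc1
Why: Same phosphonium salt formation as in step 11, now on a polyenyl carbinol, whose delocalised cation should again be trapped at the terminal CH2.

Step 15
Reactants: 12 (R)-4-(tert-butyldiphenylsilyloxy)-2,6,6-trimethylcyclohex-1-ene-1-carbaldehyde
Product: 26 (R)-[4-(tert-butyldiphenylsilyloxy)-2,6,6-trimethylcyclohex-1-en-1-yl]methanol
Conditions: NaBH4, CeCl3·7H2O, MeOH, 0 °C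
Reagents that add atoms: none
Why: Luche 1,2-reduction of the hindered enal gives the allylic alcohol that the titanium catalyst of the next step needs as a handle.

Step 16
Reactants: 26 (R)-[4-(tert-butyldiphenylsilyloxy)-2,6,6-trimethylcyclohex-1-en-1-yl]methanol
Product: 27 [(1R,2R,4S)-4-(tert-butyldiphenylsilyloxy)-1,2-epoxy-2,6,6-trimethylcyclohexyl]methanol (epoxide oxygen anti to the silyloxy group)
Conditions: Ti(Oi-Pr)4 (10 mol %), D-(−)-diethyl tartrate (12 mol %), t-BuOOH, 4 Å sieves, CH2Cl2, −20 °C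
Reagents that add atoms: tert-butyl hydroperoxide, CC(C)(C)OO
Why: Sharpless asymmetric epoxidation, in which the titanium/D-(−)-tartrate catalyst should deliver the oxygen to the face of the tetrasubstituted alkene opposite to the C3 silyloxy group (reagent control reinforced by the steric preference of the ring, a matched case) and so set C5 and C6 as the anti epoxide (1R,2R in 27).

Step 17
Reactants: 27 the anti-epoxy alcohol
Product: 28 (1R,2S,4S)-4-(tert-butyldiphenylsilyloxy)-1-(hydroxymethyl)-2,6,6-trimethylcyclohexane-1,2-diol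
Conditions: HClO4 (5 % aq.), THF, 0 °C → rt
Reagents that add atoms: water, O
Why: Acid-catalysed hydrolysis of a 2,3-epoxy alcohol, in which water should attack the protonated epoxide with inversion at C5, the tertiary carbon that is remote from the electron-withdrawing hydroxymethyl group and not neopentyl, so that the 5-OH ends cis to the 3-oxygen and trans to the untouched 6-oxygen (1R,2S in 28, which is 5S,6S once C7 is an alkene carbon).

Step 18
Reactants: 28 the triol
Product: 29 (1S,2S,4S)-4-(tert-butyldiphenylsilyloxy)-1,2-dihydroxy-2,6,6-trimethylcyclohexane-1-carbaldehyde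
Conditions: SO3·pyridine, DMSO, i-Pr2NEt, CH2Cl2, 0 °C
Reagents that add atoms: none
Why: Parikh–Doering oxidation converts only the primary alcohol because the two tertiary hydroxyls have no carbinol hydrogen and activated DMSO does not cleave 1,2-diols, and its mild amine base should avoid retro-aldol opening of the β-hydroxy aldehyde.

Step 19
Reactants: 29 the dihydroxy aldehyde
Product: 30 (1S,2S,4S)-4-(tert-butyldiphenylsilyloxy)-2,6,6-trimethyl-1,2-bis(trimethylsilyloxy)cyclohexane-1-carbaldehyde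
Conditions: Me3SiOTf, 2,6-lutidine, CH2Cl2, −78 → 0 °C
Reagents that add atoms: trimethylsilyl trifluoromethanesulfonate, C[Si](C)(C)OS(=O)(=O)C(F)(F)F
Why: Silylation with the silyl triflate caps both hindered tertiary hydroxyls, which shuts off retro-aldol and α-ketol rearrangement of the non-enolisable aldehyde under the basic olefination that follows.

Step 20
Reactants: 30 the bis(trimethylsilyl) aldehyde; 31 diethyl [(E)-3-cyano-2-methylprop-2-en-1-yl]phosphonate (sold as an E/Z mixture, usable as such)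
Product: 33 (2E,4E)-5-[(1S,2S,4S)-4-(tert-butyldiphenylsilyloxy)-2,6,6-trimethyl-1,2-bis(trimethylsilyloxy)cyclohexyl]-3-methylpenta-2,4-dienenitrile, via lithiated phosphonate 32 (not isolated)
Conditions: 31, n-BuLi, THF, −78 °C; then 30, −78 → 0 °C
Reagents that add atoms: none
Why: Horner–Wadsworth–Emmons olefination with the C5 cyano phosphonate anion should form C7=C8 with E geometry and bring in C8–C11, the minor 9Z isomer that arises from the delocalised anion being removed by chromatography.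

Step 21
Reactants: 33 the C15 dienenitrile
Product: 35 (2E,4E)-5-[(1S,2S,4S)-4-(tert-butyldiphenylsilyloxy)-2,6,6-trimethyl-1,2-bis(trimethylsilyloxy)cyclohexyl]-3-methylpenta-2,4-dienal, via N-aluminio imine 34 (not isolated)
Conditions: i-Bu2AlH, toluene, −78 °C; then wet SiO2, Et2O, 0 °C
Reagents that add atoms: water, O
Why: Partial reduction of the nitrile with i-Bu2AlH stops at the N-aluminio imine, which neutral hydrolysis on wet silica should convert into the dienal without loss of the silyl ethers.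

Step 22
Reactants: 25 the C25 phosphonium bromide; 35 the C15 dienal
Product: 37 3,3′-bis-O-(tert-butyldiphenylsilyl)-5,6-bis-O-(trimethylsilyl) derivative of the target, via phosphorus ylide 36 (not isolated)
Conditions: NaN(SiMe3)2, THF, −78 °C; then 35, −78 → 0 °C; then 50 °C, dark
Reagents that add atoms: none
Why: Wittig olefination of the polyenyl ylide with the dienal forms C11=C12 and completes the C40 skeleton, the hindered 11Z isomer formed alongside being expected to revert to the all-E polyene on gentle warming.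

Step 23
Reactants: 37 the tetrasilyl ether
Product: 38 (3S,5S,6S,3′R)-7′,8′-didehydro-5,6-dihydro-β,β-carotene-3,5,6,3′-tetrol (target)
Conditions: Bu4NF, THF, rt, dark, argon
Reagents that add atoms: none
Why: Fluoride-mediated desilylation should remove the two tert-butyldiphenylsilyl and the two trimethylsilyl groups in one operation, the polyene, the enyne and the tertiary allylic diol being stable to Bu4NF.

**Compound list**

1 | 2,2-dimethylpent-4-enal | C=CCC(C)(C)C=O | starting material
2 | 1-methoxy-3,3-dimethylhexa-1,5-diene (E/Z mixture) | C=CCC(C)(C)C=COC | intermediate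
3 | 3,3-dimethylhex-5-enal | C=CCC(C)(C)CC=O | intermediate
4 | 2-methylallylmagnesium chloride | CC(=C)C[Mg]Cl | starting material
5 | B-(2-methylallyl)diisopinocampheylborane, isopinocampheyl groups from (−)-α-pinene | CC(=C)CB([C@H]1C[C@H]2C[C@@H]([C@@H]1C)C2(C)C)[C@H]1C[C@H]2C[C@@H]([C@@H]1C)C2(C)C | intermediate (not isolated)
6 | diisopinocampheylborinate ester of alcohol 7 | C=CCC(C)(C)C[C@H](OB([C@H]1C[C@H]2C[C@@H]([C@@H]1C)C2(C)C)[C@H]1C[C@H]2C[C@@H]([C@@H]1C)C2(C)C)CC(C)=C | intermediate (not isolated)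
7 | (R)-2,6,6-trimethylnona-1,8-dien-4-ol | C=CCC(C)(C)C[C@H](O)CC(C)=C | intermediate
8 | (R)-tert-butyldiphenyl[(2,6,6-trimethylnona-1,8-dien-4-yl)oxy]silane | C=CCC(C)(C)C[C@H](O[Si](c1ccccc1)(c1ccccc1)C(C)(C)C)CC(C)=C | intermediate
9 | bis-ozonide (two 1,2,4-trioxolane rings) of diene 8 | C1(OCOO1)CC(C)(C)C[C@H](O[Si](c2ccccc2)(c2ccccc2)C(C)(C)C)CC1(C)OCOO1 | intermediate (not isolated)
10 | (S)-5-(tert-butyldiphenylsilyloxy)-3,3-dimethyl-7-oxooctanal | O=CCC(C)(C)C[C@H](O[Si](c1ccccc1)(c1ccccc1)C(C)(C)C)CC(C)=O | intermediate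
11 | (4S)-4-(tert-butyldiphenylsilyloxy)-2-hydroxy-2,6,6-trimethylcyclohexane-1-carbaldehyde (mixture at C1 and C2) | CC1(O)C[C@@H](O[Si](c2ccccc2)(c2ccccc2)C(C)(C)C)CC(C)(C)C1C=O | intermediate (not isolated)
12 | (R)-4-(tert-butyldiphenylsilyloxy)-2,6,6-trimethylcyclohex-1-ene-1-carbaldehyde | CC1=C(C=O)C(C)(C)C[C@H](O[Si](c2ccccc2)(c2ccccc2)C(C)(C)C)C1 | intermediate
13 | (R)-tert-butyl{[4-(2,2-dibromoethenyl)-3,5,5-trimethylcyclohex-3-en-1-yl]oxy}diphenylsilane | CC1=C(C=C(Br)Br)C(C)(C)C[C@H](O[Si](c2ccccc2)(c2ccccc2)C(C)(C)C)C1 | intermediate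
14 | lithium acetylide of alkyne 15 | CC1=C(C#C[Li])C(C)(C)C[C@H](O[Si](c2ccccc2)(c2ccccc2)C(C)(C)C)C1 | intermediate (not isolated)
15 | (R)-tert-butyl[(4-ethynyl-3,5,5-trimethylcyclohex-3-en-1-yl)oxy]diphenylsilane | CC1=C(C#C)C(C)(C)C[C@H](O[Si](c2ccccc2)(c2ccccc2)C(C)(C)C)C1 | intermediate
16 | but-2-yn-1-ol | CC#CCO | starting material
17 | (E)-alkenylzirconocene chloride from 16, hydroxyl bound as zirconium alkoxide | C/C(=C\CO[Zr](Cl)(C1C=CC=C1)C1C=CC=C1)[Zr](Cl)(C1C=CC=C1)C1C=CC=C1 | intermediate (not isolated)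
18 | (E)-3-iodobut-2-en-1-ol | OC/C=C(C)/I | intermediate
19 | (E)-5-[(R)-4-(tert-butyldiphenylsilyloxy)-2,6,6-trimethylcyclohex-1-en-1-yl]-3-methylpent-2-en-4-yn-1-ol | CC1=C(C#C/C(C)=C/CO)C(C)(C)C[C@H](O[Si](c2ccccc2)(c2ccccc2)C(C)(C)C)C1 | intermediate
20 | [(E)-5-{(R)-4-(tert-butyldiphenylsilyloxy)-2,6,6-trimethylcyclohex-1-en-1-yl}-3-methylpent-2-en-4-yn-1-yl]triphenylphosphonium bromide | CC1=C(C#C/C(C)=C/C[P+](c2ccccc2)(c2ccccc2)c2ccccc2)C(C)(C)C[C@H](O[Si](c2ccccc2)(c2ccccc2)C(C)(C)C)C1.[Br-] | intermediate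
21 | (2E,4E,6E)-2,7-dimethylocta-2,4,6-trienedial | O=C/C(C)=C/C=C/C=C(C)/C=O | starting material
22 | ylide of salt 20 | CC1=C(C#C/C(C)=C/C=P(c2ccccc2)(c2ccccc2)c2ccccc2)C(C)(C)C[C@H](O[Si](c2ccccc2)(c2ccccc2)C(C)(C)C)C1 | intermediate (not isolated)
23 | (2E,4E,6E,8E,10E)-13-[(R)-4-(tert-butyldiphenylsilyloxy)-2,6,6-trimethylcyclohex-1-en-1-yl]-2,7,11-trimethyltrideca-2,4,6,8,10-pentaen-12-ynal | CC1=C(C#C/C(C)=C/C=C/C(C)=C/C=C/C=C(C)/C=O)C(C)(C)C[C@H](O[Si](c2ccccc2)(c2ccccc2)C(C)(C)C)C1 | intermediate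
24 | (2E,4E,6E,8E,10E)-13-[(R)-4-(tert-butyldiphenylsilyloxy)-2,6,6-trimethylcyclohex-1-en-1-yl]-2,7,11-trimethyltrideca-2,4,6,8,10-pentaen-12-yn-1-ol | CC1=C(C#C/C(C)=C/C=C/C(C)=C/C=C/C=C(C)/CO)C(C)(C)C[C@H](O[Si](c2ccccc2)(c2ccccc2)C(C)(C)C)C1 | intermediate
25 | triphenylphosphonium bromide of alcohol 24 (phosphorus on C1 of the chain) | CC1=C(C#C/C(C)=C/C=C/C(C)=C/C=C/C=C(C)/C[P+](c2ccccc2)(c2ccccc2)c2ccccc2)C(C)(C)C[C@H](O[Si](c2ccccc2)(c2ccccc2)C(C)(C)C)C1.[Br-] | intermediate
26 | (R)-[4-(tert-butyldiphenylsilyloxy)-2,6,6-trimethylcyclohex-1-en-1-yl]methanol | CC1=C(CO)C(C)(C)C[C@H](O[Si](c2ccccc2)(c2ccccc2)C(C)(C)C)C1 | intermediate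
27 | [(1R,2R,4S)-4-(tert-butyldiphenylsilyloxy)-1,2-epoxy-2,6,6-trimethylcyclohexyl]methanol | OC[C@]12C(C)(C)C[C@H](O[Si](c3ccccc3)(c3ccccc3)C(C)(C)C)C[C@@]1(C)O2 | intermediate
28 | (1R,2S,4S)-4-(tert-butyldiphenylsilyloxy)-1-(hydroxymethyl)-2,6,6-trimethylcyclohexane-1,2-diol | OC[C@]1(O)C(C)(C)C[C@H](O[Si](c2ccccc2)(c2ccccc2)C(C)(C)C)C[C@]1(C)O | intermediate
29 | (1S,2S,4S)-4-(tert-butyldiphenylsilyloxy)-1,2-dihydroxy-2,6,6-trimethylcyclohexane-1-carbaldehyde | O=C[C@]1(O)C(C)(C)C[C@H](O[Si](c2ccccc2)(c2ccccc2)C(C)(C)C)C[C@]1(C)O | intermediate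
30 | (1S,2S,4S)-4-(tert-butyldiphenylsilyloxy)-2,6,6-trimethyl-1,2-bis(trimethylsilyloxy)cyclohexane-1-carbaldehyde | O=C[C@]1(O[Si](C)(C)C)C(C)(C)C[C@H](O[Si](c2ccccc2)(c2ccccc2)C(C)(C)C)C[C@]1(C)O[Si](C)(C)C | intermediate
31 | diethyl [(E)-3-cyano-2-methylprop-2-en-1-yl]phosphonate | CCOP(=O)(OCC)C/C(C)=C/C#N | starting material
32 | lithium salt of phosphonate 31 (delocalised carbanion) | [Li+].CCOP(=O)(OCC)[CH-]C(C)=CC#N | intermediate (not isolated)
33 | (2E,4E)-5-[(1S,2S,4S)-4-(tert-butyldiphenylsilyloxy)-2,6,6-trimethyl-1,2-bis(trimethylsilyloxy)cyclohexyl]-3-methylpenta-2,4-dienenitrile | N#C/C=C(C)/C=C/[C@]1(O[Si](C)(C)C)C(C)(C)C[C@H](O[Si](c2ccccc2)(c2ccccc2)C(C)(C)C)C[C@]1(C)O[Si](C)(C)C | intermediate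
34 | N-(diisobutylaluminio) imine of aldehyde 35 | CC(C)C[Al](CC(C)C)N=C/C=C(C)/C=C/[C@]1(O[Si](C)(C)C)C(C)(C)C[C@H](O[Si](c2ccccc2)(c2ccccc2)C(C)(C)C)C[C@]1(C)O[Si](C)(C)C | intermediate (not isolated)
35 | (2E,4E)-5-[(1S,2S,4S)-4-(tert-butyldiphenylsilyloxy)-2,6,6-trimethyl-1,2-bis(trimethylsilyloxy)cyclohexyl]-3-methylpenta-2,4-dienal | O=C/C=C(C)/C=C/[C@]1(O[Si](C)(C)C)C(C)(C)C[C@H](O[Si](c2ccccc2)(c2ccccc2)C(C)(C)C)C[C@]1(C)O[Si](C)(C)C | intermediate
36 | ylide of salt 25 | CC1=C(C#C/C(C)=C/C=C/C(C)=C/C=C/C=C(C)/C=P(c2ccccc2)(c2ccccc2)c2ccccc2)C(C)(C)C[C@H](O[Si](c2ccccc2)(c2ccccc2)C(C)(C)C)C1 | intermediate (not isolated)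
37 | 3,3′-bis-O-(tert-butyldiphenylsilyl)-5,6-bis-O-(trimethylsilyl) ether of the target | CC1=C(C#C/C(C)=C/C=C/C(C)=C/C=C/C=C(C)/C=C/C=C(C)/C=C/[C@]2(O[Si](C)(C)C)C(C)(C)C[C@H](O[Si](c3ccccc3)(c3ccccc3)C(C)(C)C)C[C@]2(C)O[Si](C)(C)C)C(C)(C)C[C@H](O[Si](c3ccccc3)(c3ccccc3)C(C)(C)C)C1 | intermediate
38 | (3S,5S,6S,3′R)-7′,8′-didehydro-5,6-dihydro-β,β-carotene-3,5,6,3′-tetrol | CC1=C(C#C/C(C)=C/C=C/C(C)=C/C=C/C=C(C)/C=C/C=C(C)/C=C/[C@]2(O)C(C)(C)C[C@H](O)C[C@]2(C)O)C(C)(C)C[C@H](O)C1 | target

**Step count**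

Total: 23 steps (step 9 is a one-step side branch).
Longest linear sequence: 15 steps (1–6, 7, 8, 10–14, 22, 23). The ring A line (1–6, 15–21, 22, 23) is equally long.

**Steps most likely to fail**

Step 6. After ring closure the silyloxy group may be lost by vinylogous elimination through a dienamine of the product (drift towards a cyclohexadienal), or condensation through the ketone may compete. Fallback, from 10 back to 12: the closure is split into addition and elimination. Keto aldehyde 10 is cyclised with proline (DMSO, rt), which should form the same C6′–C5′ bond through the aldehyde enamine but release the β-hydroxy aldehyde; this aldol, compound 11 of the list, is isolated. MsCl, Et3N and DMAP (CH2Cl2, 0 °C) then convert its tertiary hydroxyl into 4-(tert-butyldiphenylsilyloxy)-2-(methylsulfonyloxy)-2,6,6-trimethylcyclohexane-1-carbaldehyde F1, which should lose methanesulfonate in the same flask by E1cB elimination towards the aldehyde and give enal 12 without the product meeting a secondary amine.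

Step 17. Water may attack C6 instead of C5, or the developing C5 cation may rearrange (ring contraction, hydroxymethyl shift) before it is trapped. Fallback, from 27 back to 33: the epoxide is opened only after an acceptor has been attached to C6. Epoxy alcohol 27 is oxidised (SO3·pyridine, DMSO, i-Pr2NEt) to the anti-epoxy aldehyde 4-(tert-butyldiphenylsilyloxy)-1,2-epoxy-2,6,6-trimethylcyclohexane-1-carbaldehyde F2. Wittig reaction with Ph3P=CHC(O)CH3 (toluene, 80 °C) gives the epoxy enone (E)-4-[4-(tert-butyldiphenylsilyloxy)-1,2-epoxy-2,6,6-trimethylcyclohexyl]but-3-en-2-one F3. In F3 ionisation at C6 would place a cation next to the enone, so aqueous HClO4 in THF should open the epoxide at C5 with inversion to the dihydroxy enone (E)-4-[4-(tert-butyldiphenylsilyloxy)-1,2-dihydroxy-2,6,6-trimethylcyclohexyl]but-3-en-2-one F4. Double silylation (Me3SiOTf, 2,6-lutidine) gives its bis(trimethylsilyl) ether F5, and Horner–Wadsworth–Emmons reaction with the sodium salt of diethyl cyanomethylphosphonate (NaH, THF) returns to nitrile 33 after separation of the 9Z isomer.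

Step 20. The phosphonate anion may fail to add to the congested aldehyde carbonyl, or the base may strip or shift a trimethylsilyl group first. Fallback, from 30 back to 35: C7=C8 is made with a small chromium reagent and C8–C9 by cross-coupling. Takai olefination of 30 (CrCl2, CHI3, THF, 0 °C) should give the (E)-iodoalkene in which the formyl group of 30 is replaced by (E)-2-iodoethenyl F6. Stille coupling with ethyl (E)-3-(tributylstannyl)but-2-enoate (Pd(PPh3)4, CuI, DMF, rt) forms C8–C9 with both geometries fixed and gives the ethyl (2E,4E)-3-methylpenta-2,4-dienoate carrying the ring A substituent at C5 F7. Reduction with i-Bu2AlH (CH2Cl2, −78 °C) gives the corresponding (2E,4E)-dien-1-ol F8, and MnO2 (CH2Cl2, rt) oxidises it to aldehyde 35.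

**Further compounds**

F1 | step 6 | 4-(tert-butyldiphenylsilyloxy)-2-(methylsulfonyloxy)-2,6,6-trimethylcyclohexane-1-carbaldehyde | CC1(OS(C)(=O)=O)C[C@@H](O[Si](c2ccccc2)(c2ccccc2)C(C)(C)C)CC(C)(C)C1C=O
F2 | step 17 | anti-epoxy aldehyde, 4-(tert-butyldiphenylsilyloxy)-1,2-epoxy-2,6,6-trimethylcyclohexane-1-carbaldehyde | O=C[C@]12C(C)(C)C[C@H](O[Si](c3ccccc3)(c3ccccc3)C(C)(C)C)C[C@@]1(C)O2
F3 | step 17 | (E)-4-[4-(tert-butyldiphenylsilyloxy)-1,2-epoxy-2,6,6-trimethylcyclohexyl]but-3-en-2-one | CC(=O)/C=C/[C@]12C(C)(C)C[C@H](O[Si](c3ccccc3)(c3ccccc3)C(C)(C)C)C[C@@]1(C)O2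
F4 | step 17 | (E)-4-[4-(tert-butyldiphenylsilyloxy)-1,2-dihydroxy-2,6,6-trimethylcyclohexyl]but-3-en-2-one | CC(=O)/C=C/[C@]1(O)C(C)(C)C[C@H](O[Si](c2ccccc2)(c2ccccc2)C(C)(C)C)C[C@]1(C)O
F5 | step 17 | bis(trimethylsilyl) ether of F4 | CC(=O)/C=C/[C@]1(O[Si](C)(C)C)C(C)(C)C[C@H](O[Si](c2ccccc2)(c2ccccc2)C(C)(C)C)C[C@]1(C)O[Si](C)(C)C
F6 | step 20 | (E)-2-iodoethenyl analogue of 30 (CHO replaced by CH=CHI) | I/C=C/[C@]1(O[Si](C)(C)C)C(C)(C)C[C@H](O[Si](c2ccccc2)(c2ccccc2)C(C)(C)C)C[C@]1(C)O[Si](C)(C)C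
F7 | step 20 | ethyl (2E,4E)-5-[4-(tert-butyldiphenylsilyloxy)-2,6,6-trimethyl-1,2-bis(trimethylsilyloxy)cyclohexyl]-3-methylpenta-2,4-dienoate | CCOC(=O)/C=C(C)/C=C/[C@]1(O[Si](C)(C)C)C(C)(C)C[C@H](O[Si](c2ccccc2)(c2ccccc2)C(C)(C)C)C[C@]1(C)O[Si](C)(C)C
F8 | step 20 | (2E,4E)-5-[4-(tert-butyldiphenylsilyloxy)-2,6,6-trimethyl-1,2-bis(trimethylsilyloxy)cyclohexyl]-3-methylpenta-2,4-dien-1-ol | OC/C=C(C)/C=C/[C@]1(O[Si](C)(C)C)C(C)(C)C[C@H](O[Si](c2ccccc2)(c2ccccc2)C(C)(C)C)C[C@]1(C)O[Si](C)(C)C
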